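**Plan**

- Retrosynthesis (isochromene numbering): cut C7–C8 (Dieckmann), then O2–C1 and C4a–C8a (the lactone and Michael bonds of the pyranone). This leaves an open-chain (S)-ynedione, MeCO–C≡C–C5(Me)(farnesyl)–CO–Et, plus dimethyl malonate.
- Enabling feature: C8a carries two acyl carbons, the lactone carbonyl C1 and the enolised ketone C8, so C1–C8a–C8 is a malonate unit. The ring O2–C3(Me)=C4–C4a is the lactonised adduct of that malonate with a ynone. C5 is quaternary, so C7 is the only enolisable α-carbon of the C6 ketone and the carbocycle cannot aromatise.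
- Ynedione: cut the acetyl–alkyne bond (acyl Sonogashira); ethyl ketone from an ester (Weinreb); ethynyl from an acetyl group (enol phosphate elimination); C5–CH2 bond from ethyl 2-methylacetoacetate and (E,E)-farnesyl bromide.
- Forward: the chain with its quaternary centre is assembled first (steps 1–6). One flask then closes the pyranone ring and, last, the carbocycle C4a–C5–C6–C7–C8–C8a.
- Stereochemistry: C5 is set in step 2 by alkylation of the L-valine tert-butyl ester enamine (auxiliary control). It bears no hydrogen and is carried unchanged. The E,E-triene comes from farnesyl bromide.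

Key step: step 7

Assumption: in step 2 the HMPA-ligated lithio-enamine is taken to be alkylated on the face that gives the (S)-keto ester; the sense must be confirmed on the first batch, and if it is opposite, HMPA is replaced by THF, which should reverse the face with the same L-auxiliary.

**Route**

Step 1
Reactants: 1 ethyl 2-methylacetoacetate; 2 L-valine tert-butyl ester (free base)
Product: 3 ethyl (Z)-3-{[(2S)-1-tert-butoxy-3-methyl-1-oxobutan-2-yl]amino}-2-methylbut-2-enoate
Conditions: cat. BF3·OEt2, benzene, reflux, Dean–Stark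
Reagents that add atoms: none
Why: Acid-catalysed condensation of a β-keto ester with a primary amine under azeotropic removal of water (enamine formation) should give the hydrogen-bonded (Z)-enamino ester; no new stereocentre is formed and the valine centre is not at risk under these conditions.

Step 2
Reactants: 3 chiral enamino ester; 4 (2E,6E)-farnesyl bromide
Product: 6 ethyl (2S,4E,8E)-2-acetyl-2,5,9,13-tetramethyltetradeca-4,8,12-trienoate, via alkylated imine 5 (not isolated)
Conditions: LDA (1.1 equiv), toluene, –78 °C; HMPA (1 equiv); 4, –78 → –50 °C; then aq. citric acid, rt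
Reagents that add atoms: water, O (the ketone oxygen of 6 comes from the hydrolysis of 5)
Why: Auxiliary-controlled enamine alkylation: N-lithiation gives a rigid aza-enolate in which lithium is chelated by nitrogen and the tert-butyl ester carbonyl of the valine unit, the isopropyl group and the ligand on lithium leave one face open, SN2 attack on the primary allylic bromide (E geometry retained) creates the quaternary centre under auxiliary control, and mild aqueous acid hydrolyses imine 5 to the ketone and returns the auxiliary.

Step 3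
Reactants: 6 (S)-keto ester
Product: 8 ethyl (2S,4E,8E)-2-ethynyl-2,5,9,13-tetramethyltetradeca-4,8,12-trienoate, via enol phosphate 7 (not isolated)
Conditions: LDA (1.1 equiv), THF, –78 °C; ClP(O)(OEt)2; then LDA (2.3 equiv), –78 °C → rt; aq. NH4Cl
Reagents that add atoms: diethyl chlorophosphate, CCOP(=O)(Cl)OCC (its atoms stand in 7 only and leave again before 8)
Why: Methyl ketone to terminal alkyne by enol phosphate formation and β-elimination: deprotonation can occur only at the acetyl CH3 because the other α-carbon is quaternary, O-phosphorylation gives 7, and LDA-induced loss of diethyl phosphate gives the acetylide, which is protonated on work-up without touching the stereocentre.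

Step 4
Reactants: 8 alkynyl ester
Product: 9 (2S,4E,8E)-2-ethynyl-N-methoxy-N,2,5,9,13-pentamethyltetradeca-4,8,12-trienamide
Conditions: MeNH(OMe)·HCl (3 equiv), i-PrMgCl (7 equiv), THF, –20 °C → rt; aq. NH4Cl
Reagents that add atoms: N,O-dimethylhydroxylamine hydrochloride, CNOC.Cl
Why: Weinreb amide formation by aminolysis of the ester with the chloromagnesium amide of N,O-dimethylhydroxylamine; the acetylenic C–H is only deprotonated by the excess Grignard reagent and returns on work-up.

Step 5
Reactants: 9 Weinreb amide
Product: 10 (4S,6E,10E)-4-ethynyl-4,7,11,15-tetramethylhexadeca-6,10,14-trien-3-one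
Conditions: EtMgBr (3 equiv), THF, 0 °C → rt; aq. NH4Cl
Reagents that add atoms: ethylmagnesium bromide, CC[Mg]Br
Why: Weinreb ketone synthesis: the magnesium-chelated tetrahedral adduct does not collapse before work-up, so only one ethyl group should be delivered, while the alkyne sits as its magnesium acetylide.

Step 6
Reactants: 10 ethynyl ketone
Product: 11 (4S,6E,10E)-4,7,11,15-tetramethyl-4-(3-oxobut-1-yn-1-yl)hexadeca-6,10,14-trien-3-one
Conditions: AcCl (1.5 equiv), PdCl2(PPh3)2 (2 mol %), CuI (4 mol %), Et3N (2 equiv), THF, rt
Reagents that add atoms: acetyl chloride, CC(=O)Cl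
Why: Acyl Sonogashira coupling of a terminal alkyne with an acid chloride should give the conjugated ynone at room temperature, conditions that leave the ketone, the trisubstituted alkenes and the hydrogen-free quaternary centre alone.

Step 7
Reactants: 11 (S)-ynedione; 12 dimethyl malonate
Product: 15 (5S)-8-hydroxy-3,5,7-trimethyl-5-[(2E,6E)-3,7,11-trimethyldodeca-2,6,10-trien-1-yl]-1H-isochromene-1,6(5H)-dione, via Michael adduct 13 (not isolated), via pyranone ester 14 (not isolated)
Conditions: (i) 12 (1.3 equiv), NaHMDS (1.1 equiv), THF, 0 → 50 °C; (ii) NaHMDS (2.5 equiv), –78 → 0 °C; (iii) 1 M HCl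
Reagents that add atoms: none
Why: Sodio-malonate adds to the ynone β-carbon (C4a, Michael addition) to give 13 as a delocalised anion whose E and Z forms interconvert, and the enolate oxygen of the acetyl group then attacks one malonate ester (6-exo-trig lactonisation, loss of methoxide) to give the 2-pyranone 14. The second portion of base enolises the ethyl ketone at C7 and this enolate attacks the remaining ester carbon C8 (6-(enolendo)-exo-trig Dieckmann closure, loss of methoxide), so the carbocycle closes last; deprotonation of the new β-diketone drives the sequence and acid should release the conjugated enol hydrogen-bonded to the lactone carbonyl. The closest known reactions are the synthesis of 2-oxo-2H-pyran-3-carboxylates from malonates and alkynyl ketones and the Dieckmann-type acylation of a ketone enolate by a neighbouring ester (Michael–Claisen annulation logic). No stereocentre is created: C5 is fully substituted, has no acidic hydrogen and should pass through unchanged. The order of ring closure is secured by base stoichiometry, since in stage (i) the single equivalent of base is stored in the stabilised anion of 13 and no ketone enolate can form before the pyranone exists. The site of the Dieckmann closure is secured by geometry, since across C4a=C8a the exocyclic ester is cis to C5 whereas the lactone carbonyl is held trans in the ring and out of reach, and C-acylation over O-acylation is favoured by formation of the stable β-diketonate.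

**Compound list**

1 | ethyl 2-methylacetoacetate (racemic) | CCOC(=O)C(C)C(C)=O | starting material
2 | L-valine tert-butyl ester (free base; also obtainable from its hydrochloride by a basic wash) | CC(C)[C@H](N)C(=O)OC(C)(C)C | starting material
3 | ethyl (Z)-3-{[(2S)-1-tert-butoxy-3-methyl-1-oxobutan-2-yl]amino}-2-methylbut-2-enoate | CCOC(=O)/C(C)=C(C)\N[C@@H](C(C)C)C(=O)OC(C)(C)C | intermediate
4 | (2E,6E)-farnesyl bromide | CC(C)=CCC/C(C)=C/CC/C(C)=C/CBr | starting material
5 | ethyl (2S,4E,8E)-2-(1-{[(2S)-1-tert-butoxy-3-methyl-1-oxobutan-2-yl]imino}ethyl)-2,5,9,13-tetramethyltetradeca-4,8,12-trienoate (alkylated imine, formed in the flask) | CC(C)=CCC/C(C)=C/CC/C(C)=C/C[C@](C(C)=N[C@@H](C(C)C)C(=O)OC(C)(C)C)(C)C(=O)OCC | intermediate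
6 | ethyl (2S,4E,8E)-2-acetyl-2,5,9,13-tetramethyltetradeca-4,8,12-trienoate | CC(C)=CCC/C(C)=C/CC/C(C)=C/C[C@](C(C)=O)(C)C(=O)OCC | intermediate
7 | ethyl (2S,4E,8E)-2-[1-(diethoxyphosphoryloxy)ethenyl]-2,5,9,13-tetramethyltetradeca-4,8,12-trienoate (enol phosphate, formed in the flask) | CC(C)=CCC/C(C)=C/CC/C(C)=C/C[C@](C(=C)OP(=O)(OCC)OCC)(C)C(=O)OCC | intermediate
8 | ethyl (2S,4E,8E)-2-ethynyl-2,5,9,13-tetramethyltetradeca-4,8,12-trienoate | CC(C)=CCC/C(C)=C/CC/C(C)=C/C[C@](C#C)(C)C(=O)OCC | intermediate
9 | (2S,4E,8E)-2-ethynyl-N-methoxy-N,2,5,9,13-pentamethyltetradeca-4,8,12-trienamide | CC(C)=CCC/C(C)=C/CC/C(C)=C/C[C@](C#C)(C)C(=O)N(C)OC | intermediate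
10 | (4S,6E,10E)-4-ethynyl-4,7,11,15-tetramethylhexadeca-6,10,14-trien-3-one | CC(C)=CCC/C(C)=C/CC/C(C)=C/C[C@](C#C)(C)C(=O)CC | intermediate
11 | (4S,6E,10E)-4,7,11,15-tetramethyl-4-(3-oxobut-1-yn-1-yl)hexadeca-6,10,14-trien-3-one | CC(C)=CCC/C(C)=C/CC/C(C)=C/C[C@](C#CC(C)=O)(C)C(=O)CC | intermediate
12 | dimethyl malonate | COC(=O)CC(=O)OC | starting material
13 | dimethyl 2-{(1E/Z)-3-oxo-1-[(4S,6E,10E)-4,7,11,15-tetramethyl-3-oxohexadeca-6,10,14-trien-4-yl]but-1-en-1-yl}malonate (Michael adduct, formed in the flask) | CC(C)=CCC/C(C)=C/CC/C(C)=C/C[C@](C(=CC(C)=O)C(C(=O)OC)C(=O)OC)(C)C(=O)CC | intermediate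
14 | methyl 6-methyl-2-oxo-4-[(4S,6E,10E)-4,7,11,15-tetramethyl-3-oxohexadeca-6,10,14-trien-4-yl]-2H-pyran-3-carboxylate (pyranone ester, formed in the flask) | CC(C)=CCC/C(C)=C/CC/C(C)=C/C[C@](c1cc(C)oc(=O)c1C(=O)OC)(C)C(=O)CC | intermediate
15 | 5-farnesyl-isochromene, (5S)-8-hydroxy-3,5,7-trimethyl-5-[(2E,6E)-3,7,11-trimethyldodeca-2,6,10-trien-1-yl]-1H-isochromene-1,6(5H)-dione | CC(C)=CCC/C(C)=C/CC/C(C)=C/C[C@]1(C)C(=O)C(C)=C(O)c2c1cc(C)oc2=O | target

**Count and risks**

Total step count: 7. Longest linear sequence: 7 steps (1 → 15).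

Steps most likely to fail:

1. Step 7. The conjugate addition may be slow at the alkyne carbon next to the quaternary centre. Methoxide set free in the flask may attack the C6 ketone and cleave the C5–C6 bond (retro-Claisen) before ring closure. Unproductive deprotonation of the pyranone methyl group may lead to intermolecular condensation. The fallback sets out from 11 and returns at 15, with a smaller and more acidic donor and a ring closure free of strong base and alkoxide. Ynedione 11 is treated with Meldrum's acid and catalytic Et3N in MeCN. The conjugate adduct F1 should lactonise in the flask, with loss of acetone, to 6-methyl-2-oxo-4-[(4S,6E,10E)-4,7,11,15-tetramethyl-3-oxohexadeca-6,10,14-trien-4-yl]-2H-pyran-3-carboxylic acid F2. The acid is esterified with pentafluorophenol (EDC, cat. DMAP, CH2Cl2) to the pentafluorophenyl ester F3. Soft enolisation of the ethyl ketone (MgBr2·OEt2, i-Pr2NEt, CH2Cl2, rt) should then close the carbocycle by intramolecular C-acylation to give 15.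

2. Step 2. Facial selectivity in the alkylation of the acyclic lithio-enamine may be insufficient or of the wrong sense, and N-alkylation may compete. The fallback sets out from 1 and 4 and returns at 6, replacing asymmetric induction by resolution. Keto ester 1 is alkylated with 4 without auxiliary (K2CO3, acetone, reflux) to the racemic keto ester F4. Preparative chromatography on a chiral stationary phase gives 6, and the (R)-enantiomer F5 is set aside.

3. Step 4. Acyl substitution at the neopentyl-type ester may stay incomplete, and the same hindrance may slow the Grignard addition of step 5 or divert it to loss of the N-methoxy group. The fallback sets out from 8 and returns at 10 by a redox sequence that avoids the amide. Ester 8 is reduced with DIBAL-H (CH2Cl2, –78 → 0 °C) to the primary alcohol F6. Dess–Martin oxidation gives the non-enolisable aldehyde F7. Excess EtMgBr (the alkyne is deprotonated) adds to give the secondary alcohol F8 as both carbinol epimers. A second Dess–Martin oxidation gives 10.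

**Further compounds**

F1 | step 7 | 2,2-dimethyl-5-{(1E/Z)-3-oxo-1-[(4S,6E,10E)-4,7,11,15-tetramethyl-3-oxohexadeca-6,10,14-trien-4-yl]but-1-en-1-yl}-1,3-dioxane-4,6-dione | CC(C)=CCC/C(C)=C/CC/C(C)=C/C[C@](C(=CC(C)=O)C1C(=O)OC(C)(C)OC1=O)(C)C(=O)CC
F2 | step 7 | 6-methyl-2-oxo-4-[(4S,6E,10E)-4,7,11,15-tetramethyl-3-oxohexadeca-6,10,14-trien-4-yl]-2H-pyran-3-carboxylic acid | CC(C)=CCC/C(C)=C/CC/C(C)=C/C[C@](c1cc(C)oc(=O)c1C(=O)O)(C)C(=O)CC
F3 | step 7 | pentafluorophenyl 6-methyl-2-oxo-4-[(4S,6E,10E)-4,7,11,15-tetramethyl-3-oxohexadeca-6,10,14-trien-4-yl]-2H-pyran-3-carboxylate | CC(C)=CCC/C(C)=C/CC/C(C)=C/C[C@](c1cc(C)oc(=O)c1C(=O)Oc2c(F)c(F)c(F)c(F)c2F)(C)C(=O)CC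
F4 | step 2 | ethyl (4E,8E)-2-acetyl-2,5,9,13-tetramethyltetradeca-4,8,12-trienoate (racemic) | CC(C)=CCC/C(C)=C/CC/C(C)=C/CC(C(C)=O)(C)C(=O)OCC
F5 | step 2 | ethyl (2R,4E,8E)-2-acetyl-2,5,9,13-tetramethyltetradeca-4,8,12-trienoate | CC(C)=CCC/C(C)=C/CC/C(C)=C/C[C@@](C(C)=O)(C)C(=O)OCC
F6 | step 4 | (2S,4E,8E)-2-ethynyl-2,5,9,13-tetramethyltetradeca-4,8,12-trien-1-ol | CC(C)=CCC/C(C)=C/CC/C(C)=C/C[C@](C#C)(C)CO
F7 | step 4 | (2S,4E,8E)-2-ethynyl-2,5,9,13-tetramethyltetradeca-4,8,12-trienal | CC(C)=CCC/C(C)=C/CC/C(C)=C/C[C@](C#C)(C)C=O
F8 | step 4 | (4S,6E,10E)-4-ethynyl-4,7,11,15-tetramethylhexadeca-6,10,14-trien-3-ol (both C3 epimers) | CC(C)=CCC/C(C)=C/CC/C(C)=C/C[C@](C#C)(C)C(O)CC
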